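**Retrosynthetic overview**
- Feature: the ring-fusion carbon C7a carries N1. It lies between C7 (bearing Br) and C3a (bonded to C3), so both positions ortho to nitrogen map onto the two equivalent C–Br bonds of symmetric 2,6-dibromoaniline.
- C2–Br and C3–Br are removed first. C2–Br comes from electrophilic bromination, and C3–Br from ipso bromodecarboxylation of 7-bromoindole-3-carboxylic acid, whose carboxyl group marks C3.
- C3–C3a is cut by a palladium-catalysed intramolecular enamine arylation of methyl (Z)-3-[(2,6-dibromophenyl)amino]acrylate. One bromine is spent in the closure and the other stays as C7–Br.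
- N1–C2 goes back to an acid-catalysed condensation of 2,6-dibromoaniline with methyl 3,3-dimethoxypropanoate.
- Ring order: the benzene ring is bought, and the pyrrole ring is the only ring formed (step 2).

Key step: step 2

Remark: 2,6-dibromoaniline is a weakly basic, doubly ortho-hindered amine, so the three-carbon ester unit is attached under acid catalysis from the acetal and not by uncatalysed addition to an alkynoate; the N–H 2,3-dibromoindole unit of the target is treated as sensitive to light, acid and moisture.

**Step 1**
Reactants: 1 2,6-dibromoaniline; 2 methyl 3,3-dimethoxypropanoate
Product: 3 methyl (Z)-3-[(2,6-dibromophenyl)amino]acrylate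
Conditions: 2 (1.5 equiv), p-TsOH·H2O (5 mol %), toluene, reflux, MeOH distilled off
Reagents that add atoms: methyl 3,3-dimethoxypropanoate (2), COC(=O)CC(OC)OC
Why: This is an acid-catalysed acetal exchange–elimination (enamine condensation of a masked formylacetate), in which the acid ionises the acetal to an oxocarbenium ion reactive enough for the weakly basic amine (which stays largely unprotonated), removal of two MeOH drives the equilibrium, and the intramolecular N–H···O=C hydrogen bond favours the Z isomer.

**Step 2**
Reactants: 3 methyl (Z)-3-[(2,6-dibromophenyl)amino]acrylate
Product: 5 methyl 7-bromo-1H-indole-3-carboxylate, via methyl 7-bromo-3H-indole-3-carboxylate 4 (not isolated)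
Conditions: Pd(OAc)2 (5 mol %), P(o-tol)3 (12 mol %), DABCO (2.5 equiv), DMF (0.05 M), 105 °C, N2
Reagents that add atoms: none
Why: Pd(OAc)2 is reduced in situ by the phosphine to zerovalent palladium, which inserts into one C–Br bond of 3; the enamine β-carbon (α to the ester, the future C3) then replaces bromide on the divalent arylpalladium centre, DABCO removes the N–H proton, and the six-membered azapalladacycle (Pd, C3a, C7a, N1, C2, C3) undergoes reductive elimination to form C3–C3a. The 3H-indole 4 released in this way tautomerises at once to the aromatic 1H-indole 5, so the C3 stereocentre of 4 is transient, no stereocentre has to be controlled, and the Z/E geometry of 3 is erased. The closest known reaction type is the palladium-catalysed cyclisation of N-(2-haloaryl) enaminoesters and enaminones to indole-3-carboxylates and 3-acylindoles (intramolecular enamine C-arylation, a formal Heck reaction). The pyrrole ring closes in a formal 5-endo-trig mode, which is feasible because the C–C bond arises by contraction of the six-membered palladacycle and not by a strained syn-carbopalladation. The step needs mono-reaction of a dibromide: the two C–Br bonds of 3 are equivalent by symmetry, so it does not matter which one reacts, and once the ring is closed the remaining C7–Br has no tethered nucleophile and can react only through slower intermolecular pathways. These pathways are further held down by dilution, by stopping at full conversion of 3, and by DABCO, whose bridgehead nitrogen atoms cannot form an iminium ion and so cannot pass a hydride to palladium for hydrodebromination.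

**Step 3**
Reactants: 5 methyl 7-bromo-1H-indole-3-carboxylate
Product: 7 7-bromo-1H-indole-3-carboxylic acid, via sodium 7-bromo-1H-indole-3-carboxylate 6 (not isolated)
Conditions: NaOH (5 equiv, 2 M aq), MeOH–THF, 65 °C; then 1 M HCl, 0 °C, pH 3
Reagents that add atoms: sodium hydroxide, [Na+].[OH-]
Why: This is a saponification (acyl–oxygen ester hydrolysis) in which the vinylogous-carbamate ester is sluggish and needs heat and excess hydroxide, conditions the aryl bromide tolerates, and cold acidification should precipitate acid 7 without protodecarboxylation.

**Step 4**
Reactants: 7 7-bromo-1H-indole-3-carboxylic acid; 8 N-bromosuccinimide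
Product: 10 2,3,7-tribromo-1H-indole, via 3,7-dibromo-1H-indole 9 (not isolated)
Conditions: 8 (2.05 equiv, two portions), DMF, −10 °C to rt, dark
Reagents that add atoms: N-bromosuccinimide (8), O=C1CCC(=O)N1Br
Why: This combines electrophilic ipso bromodecarboxylation (halodecarboxylation of an electron-rich heteroaromatic acid) with electrophilic C2 bromination of a 3-bromoindole, in which bromonium transfer to the most nucleophilic position C3 gives a σ-complex that rearomatises by losing CO2 to give 9, the second equivalent fills the only free pyrrole position C2, and the 7-bromo substituent deactivates the benzene ring against further bromination.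

**Compound list**
1 | 2,6-dibromoaniline | Nc1c(Br)cccc1Br | starting material
2 | methyl 3,3-dimethoxypropanoate | COC(=O)CC(OC)OC | starting material
3 | methyl (Z)-3-[(2,6-dibromophenyl)amino]acrylate | COC(=O)/C=C\Nc1c(Br)cccc1Br | intermediate
4 | methyl 7-bromo-3H-indole-3-carboxylate (racemic, not isolated) | COC(=O)C1C=Nc2c(Br)cccc12 | intermediate
5 | methyl 7-bromo-1H-indole-3-carboxylate | COC(=O)c1c[nH]c2c(Br)cccc12 | intermediate
6 | sodium 7-bromo-1H-indole-3-carboxylate (not isolated) | [Na+].[O-]C(=O)c1c[nH]c2c(Br)cccc12 | intermediate
7 | 7-bromo-1H-indole-3-carboxylic acid | OC(=O)c1c[nH]c2c(Br)cccc12 | intermediate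
8 | N-bromosuccinimide | O=C1CCC(=O)N1Br | starting material
9 | 3,7-dibromo-1H-indole (not isolated) | Brc1c[nH]c2c(Br)cccc12 | intermediate
10 | 2,3,7-tribromo-1H-indole | Brc1[nH]c2c(Br)cccc2c1Br | target

Total step count: 4
Longest linear sequence: 4

**Steps most likely to fail**

**Step 2.**
- Risk: ring closure may be slow compared with reduction of the arylpalladium intermediate (hydrodebromination). Renewed oxidative addition at the surviving C7–Br may also cause loss of bromine or oligomerisation.
- Fallback: it sets out from 1 and builds the pyrrole ring from an alkyne instead of an enamine.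
- Sonogashira mono-coupling of 1 (twofold excess, surplus recovered) with trimethylsilylacetylene (PdCl2(PPh3)2, CuI, Et3N, sealed tube, 80 °C) should give 2-bromo-6-[(trimethylsilyl)ethynyl]aniline F1.
- K2CO3 in MeOH at rt removes the silyl group to give 2-bromo-6-ethynylaniline F2.
- CuI in DMF at 100 °C under N2 closes N1–C2 by 5-endo-dig hydroamination to 7-bromo-1H-indole F3.
- F3 with one equivalent of 8 in DMF at 0 °C gives 9, where the fallback comes back to the route in the flask of step 4. Step 3 is bypassed.

**Step 4.**
- Risk: possible problems are over-bromination of the benzene ring, oxidation of the dibrominated pyrrole ring by adventitious water, and decay of the N–H product during isolation.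
- Fallback: it sets out from 7 and installs the C2 bromine by directed deprotonation instead of electrophilic substitution.
- One equivalent of 8 is used and 9 is isolated.
- Boc2O with catalytic DMAP in MeCN gives tert-butyl 3,7-dibromo-1H-indole-1-carboxylate F4.
- LDA in THF at −78 °C removes the C2 proton without bromine–lithium exchange. Quenching with BrCCl2CCl2Br then gives tert-butyl 2,3,7-tribromo-1H-indole-1-carboxylate F5, which should be robust enough to purify.
- K2CO3 in MeOH at rt cleaves the carbamate as the last operation, and the fallback comes back to the route at 10.

**Step 1.**
- Risk: condensation may be incomplete because the hindered amine is a poor nucleophile, while acid-induced self-condensation of the formylacetate equivalent consumes 2.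
- Fallback: it sets out from 1 and relies on N–H acidity instead of nitrogen nucleophilicity.
- Trifluoroacetic anhydride and pyridine in CH2Cl2 give N-(2,6-dibromophenyl)-2,2,2-trifluoroacetamide F6.
- DABCO-catalysed (10 mol %) conjugate addition of F6 to methyl propiolate in MeCN at rt gives methyl (E)-3-[N-(2,6-dibromophenyl)-2,2,2-trifluoroacetamido]acrylate F7.
- K2CO3 in MeOH at 0 °C to rt removes the trifluoroacetyl group. The freed N–H enaminoester settles as the hydrogen-bonded Z isomer, so the fallback comes back to the route at 3.

**Further compounds**
F1 | step 2 | 2-bromo-6-[(trimethylsilyl)ethynyl]aniline | Nc1c(Br)cccc1C#C[Si](C)(C)C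
F2 | step 2 | 2-bromo-6-ethynylaniline | Nc1c(Br)cccc1C#C
F3 | step 2 | 7-bromo-1H-indole | Brc1cccc2cc[nH]c12
F4 | step 4 | tert-butyl 3,7-dibromo-1H-indole-1-carboxylate | CC(C)(C)OC(=O)n1cc(Br)c2cccc(Br)c12
F5 | step 4 | tert-butyl 2,3,7-tribromo-1H-indole-1-carboxylate | CC(C)(C)OC(=O)n1c(Br)c(Br)c2cccc(Br)c12
F6 | step 1 | N-(2,6-dibromophenyl)-2,2,2-trifluoroacetamide | O=C(Nc1c(Br)cccc1Br)C(F)(F)F
F7 | step 1 | methyl (E)-3-[N-(2,6-dibromophenyl)-2,2,2-trifluoroacetamido]acrylate | COC(=O)/C=C/N(C(=O)C(F)(F)F)c1c(Br)cccc1Br
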